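A direct plan would set C4 by chirality transfer in an aromatic Claisen rearrangement of the chiral secondary cinnamyl-type aryl ether A1, which near 185 °C would give the C-allyl phenol A2. Ethenolysis would trim the propenyl group to give the vinyl compound A3, hydroboration–oxidation would give the primary alcohol A4, and chalcone formation, oxidative lactonisation and debenzylation would follow. Weakest would be the thermal rearrangement, since such an ether could ionise and shift [1,3], eroding the only stereocentre. The ethenolysis would only remove one carbon and would expose the allylic centre to ruthenium hydride isomerisation. The hydroboration would run beside a free aryl methyl ketone, where carbonyl reduction would compete.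

The route rests on cutting the lactone ring (ring B) at C3–C4 and O1–C2. C4 is benzylic and ortho to the lactone oxygen O1 on the phloroglucinol ring (ring A), so the dihydrocoumarin is a latent ortho-quinone methide plus an acetate unit. A racemic benzylic sulfone, made in one three-component step, would lose sulfinate to the planar quinone methide; a bifunctional squaramide would guide Meldrum's acid to one face, and lactonisation–decarboxylation would close ring B. One stereoconvergent operation would thus set C4 and build the lactone on O1, the only free phenol. No thermal chirality transfer, carbon trimming, hydroboration or alcohol oxidation would be needed.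

Key step: step 2

Remark: the squaramide in step 2 is defined as the pseudo-enantiomer that delivers the 4R series.

**Step 1**
Reactants: 1 1-[2,4-bis(benzyloxy)-6-hydroxyphenyl]ethan-1-one; 2 benzaldehyde; 3 sodium 4-methylbenzenesulfinate
Product: 5 1-{4,6-bis(benzyloxy)-2-hydroxy-3-[(4-methylbenzenesulfonyl)(phenyl)methyl]phenyl}ethan-1-one (racemic), via benzhydrol 4 (not isolated)
Conditions: 2 (1.3 equiv), 3 (2 equiv), HCO2H–H2O (3:1), CH2Cl2, rt
Reagents that add atoms: none
Why: Acid-promoted three-component α-sulfonylbenzylation (Friedel–Crafts hydroxyalkylation, then ionisation of benzhydrol 4 and capture of the benzylic cation by sulfinate): the ring carbon between the free hydroxyl and a benzyloxy group is the only position ortho to the phenol and is less hindered than the carbon flanked by two benzyloxy groups, excess sulfinate should outcompete a second arylation, and the configuration of the new centre is irrelevant because step 2 erases it.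

**Step 2**
Reactants: 5 1-{4,6-bis(benzyloxy)-2-hydroxy-3-[(4-methylbenzenesulfonyl)(phenyl)methyl]phenyl}ethan-1-one (racemic); 6 2,2-dimethyl-1,3-dioxane-4,6-dione (Meldrum's acid)
Product: 10 (4R)-8-acetyl-5,7-bis(benzyloxy)-4-phenyl-3,4-dihydro-2H-chromen-2-one, via ortho-quinone methide 7 (not isolated), via Meldrum's acid adduct 8 (not isolated), via lactone acid 9 (not isolated)
Conditions: 6 (1.5 equiv), N-[3,5-bis(trifluoromethyl)phenyl]squaramide of 9-amino-9-deoxy-epi-quinidine or 9-amino-9-deoxy-epi-quinine (10 mol %; pseudo-enantiomer chosen for the drawn configuration), 5 % aq. NaHCO3, CH2Cl2, 0 °C; organic phase separated, then p-toluenesulfonic acid monohydrate (30 mol %), toluene, 90 °C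
Reagents that add atoms: none
Why: Bicarbonate and the quinuclidine of the catalyst trigger 1,4-elimination of sulfinate from the phenol of 5 to the planar ortho-quinone methide 7 (both enantiomers of 5 converge), and the quinuclidinium-bound Meldrum's acid enolate adds to its exocyclic carbon with rearomatisation to give 8. The closest known reaction type is the squaramide-catalysed conjugate addition of Meldrum's acid to ortho-quinone methides generated in situ from 2-(1-sulfonylalkyl)phenols under two-phase basic conditions, which leads to 4-substituted 3,4-dihydrocoumarins. Ring B closes in the acidic second stage by 6-exo-trig attack of the phenolic oxygen on a Meldrum's carbonyl with loss of acetone, and the malonic-type acid 9 then loses CO2, so that the whole is a formal [4+2] annulation of 7 with an acetate unit. C4, the only stereocentre that persists, is set under catalyst control: the squaramide N–H pair binds the quinone methide carbonyl and the adjacent acetyl oxygen while the protonated quinuclidine delivers the enolate to one face; C3 of 9 is stereolabile and is erased. The step needs the catalysed addition to outrun the racemic background addition and the retro-addition, which the weak two-phase base (low stationary concentration of 7), low temperature and prompt acidification should secure. It also needs lactone closure on O1 alone, which is certain because the chelated hydroxyl beside the acetyl group is the only free phenol and the other two ring oxygens are benzylated.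

**Step 3**
Reactants: 10 (4R)-8-acetyl-5,7-bis(benzyloxy)-4-phenyl-3,4-dihydro-2H-chromen-2-one; 11 3,4-bis(methoxymethoxy)benzaldehyde
Product: 14 (3R)-3-{4,6-bis(benzyloxy)-3-[(2E)-3-[3,4-bis(methoxymethoxy)phenyl]prop-2-enoyl]-2-hydroxyphenyl}-3-phenylpropanoic acid, via ring-opened keto acid 12 (not isolated), via aldol 13 (not isolated)
Conditions: KOH (50 % aq., 15 equiv), EtOH–THF, rt; then 1 M HCl to pH 4, 0 °C
Reagents that add atoms: potassium hydroxide, [K+].[OH-]
Why: Claisen–Schmidt condensation, in which hydroxide first opens the aryl lactone to the phenoxide carboxylate of 12 (taking the acidic lactone α-hydrogens out of play), the methyl ketone enolate adds to the non-enolisable aldehyde and aldol 13 dehydrates by E1cB to the E-enone; benzyl ethers and methoxymethyl acetals are inert to base and the diarylmethine C–H is not acidic, so the stereocentre should be untouched.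

**Step 4**
Reactants: 14 (3R)-3-{4,6-bis(benzyloxy)-3-[(2E)-3-[3,4-bis(methoxymethoxy)phenyl]prop-2-enoyl]-2-hydroxyphenyl}-3-phenylpropanoic acid
Product: 16 (4R)-5,7-bis(benzyloxy)-8-{(2E)-3-[3,4-bis(methoxymethoxy)phenyl]prop-2-enoyl}-4-phenyl-3,4-dihydro-2H-chromen-2-one, via O-acylisourea 15 (not isolated)
Conditions: EDC·HCl [N-(3-dimethylaminopropyl)-N′-ethylcarbodiimide hydrochloride] (1.5 equiv), 4-(dimethylamino)pyridine (10 mol %), CH2Cl2, 0 °C → rt
Reagents that add atoms: none
Why: Steglich-type carbodiimide lactonisation (6-exo-trig acyl transfer to the only free phenol, held beside the activated carboxyl by the flanking benzyloxy and phenyl groups) under neutral conditions that should keep the acetals, the enone geometry and C4 intact and that close off conjugate addition of the phenol to the enone.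

**Step 5**
Reactants: 16 (4R)-5,7-bis(benzyloxy)-8-{(2E)-3-[3,4-bis(methoxymethoxy)phenyl]prop-2-enoyl}-4-phenyl-3,4-dihydro-2H-chromen-2-one
Product: 17 (4R)-8-[(2E)-3-(3,4-dihydroxyphenyl)prop-2-enoyl]-5,7-dihydroxy-4-phenyl-3,4-dihydro-2H-chromen-2-one
Conditions: BCl3 (10 equiv), C6HMe5 (6 equiv), CH2Cl2, −78 → −20 °C; then H2O, 0 °C
Reagents that add atoms: none
Why: Lewis acid dealkylation with pentamethylbenzene as a non-coordinating cation scavenger, in which BCl3 cleaves the two aryl benzyl ethers and the two methoxymethyl acetals at low temperature, the scavenger takes up the benzyl cations so that ring A is not C-benzylated, and the enone (which rules out hydrogenolysis), the lactone and C4 are left alone.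

**Compound list**
1 | 1-[2,4-bis(benzyloxy)-6-hydroxyphenyl]ethan-1-one | CC(=O)c1c(O)cc(OCc2ccccc2)cc1OCc1ccccc1 | starting material
2 | benzaldehyde | O=Cc1ccccc1 | starting material
3 | sodium 4-methylbenzenesulfinate | Cc1ccc(cc1)S(=O)[O-].[Na+] | starting material
4 | 1-{4,6-bis(benzyloxy)-2-hydroxy-3-[hydroxy(phenyl)methyl]phenyl}ethan-1-one (racemic) | CC(=O)c1c(O)c(C(O)c2ccccc2)c(OCc2ccccc2)cc1OCc1ccccc1 | intermediate
5 | 1-{4,6-bis(benzyloxy)-2-hydroxy-3-[(4-methylbenzenesulfonyl)(phenyl)methyl]phenyl}ethan-1-one (racemic) | CC(=O)c1c(O)c(C(c2ccccc2)S(=O)(=O)c2ccc(C)cc2)c(OCc2ccccc2)cc1OCc1ccccc1 | intermediate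
6 | 2,2-dimethyl-1,3-dioxane-4,6-dione (Meldrum's acid) | CC1(C)OC(=O)CC(=O)O1 | starting material
7 | 2-acetyl-3,5-bis(benzyloxy)-6-benzylidenecyclohexa-2,4-dien-1-one (alkene geometry not assigned) | CC(=O)C1=C(OCc2ccccc2)C=C(OCc2ccccc2)C(=Cc2ccccc2)C1=O | intermediate
8 | 5-[(R)-[3-acetyl-4,6-bis(benzyloxy)-2-hydroxyphenyl](phenyl)methyl]-2,2-dimethyl-1,3-dioxane-4,6-dione | CC1(C)OC(=O)C(C(=O)O1)[C@H](c1ccccc1)c1c(O)c(C(C)=O)c(OCc2ccccc2)cc1OCc1ccccc1 | intermediate
9 | (4R)-8-acetyl-5,7-bis(benzyloxy)-2-oxo-4-phenyl-3,4-dihydro-2H-chromene-3-carboxylic acid (C3 epimers, trans expected to predominate) | O=C1C(C(=O)O)[C@H](c2ccccc2)c2c(OCc3ccccc3)cc(OCc3ccccc3)c(C(C)=O)c2O1 | intermediate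
10 | (4R)-8-acetyl-5,7-bis(benzyloxy)-4-phenyl-3,4-dihydro-2H-chromen-2-one | O=C1C[C@H](c2ccccc2)c2c(OCc3ccccc3)cc(OCc3ccccc3)c(C(C)=O)c2O1 | intermediate
11 | 3,4-bis(methoxymethoxy)benzaldehyde | COCOc1ccc(C=O)cc1OCOC | starting material
12 | (3R)-3-[3-acetyl-4,6-bis(benzyloxy)-2-hydroxyphenyl]-3-phenylpropanoic acid (dipotassium salt in the flask) | OC(=O)C[C@H](c1ccccc1)c1c(O)c(C(C)=O)c(OCc2ccccc2)cc1OCc1ccccc1 | intermediate
13 | (3R)-3-{4,6-bis(benzyloxy)-3-[3-(3,4-bis(methoxymethoxy)phenyl)-3-hydroxypropanoyl]-2-hydroxyphenyl}-3-phenylpropanoic acid (both carbinol epimers) | OC(=O)C[C@H](c1ccccc1)c1c(O)c(C(=O)CC(O)c2ccc(OCOC)c(OCOC)c2)c(OCc2ccccc2)cc1OCc1ccccc1 | intermediate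
14 | (3R)-3-{4,6-bis(benzyloxy)-3-[(2E)-3-[3,4-bis(methoxymethoxy)phenyl]prop-2-enoyl]-2-hydroxyphenyl}-3-phenylpropanoic acid | OC(=O)C[C@H](c1ccccc1)c1c(O)c(C(=O)/C=C/c2ccc(OCOC)c(OCOC)c2)c(OCc2ccccc2)cc1OCc1ccccc1 | intermediate
15 | O-acylisourea of acid 14 (carboxyl oxygen bound to the C(=NEt)NH(CH2)3NMe2 group of EDC) | CCN=C(NCCCN(C)C)OC(=O)C[C@H](c1ccccc1)c1c(O)c(C(=O)/C=C/c2ccc(OCOC)c(OCOC)c2)c(OCc2ccccc2)cc1OCc1ccccc1 | intermediate
16 | (4R)-5,7-bis(benzyloxy)-8-{(2E)-3-[3,4-bis(methoxymethoxy)phenyl]prop-2-enoyl}-4-phenyl-3,4-dihydro-2H-chromen-2-one | O=C1C[C@H](c2ccccc2)c2c(OCc3ccccc3)cc(OCc3ccccc3)c(C(=O)/C=C/c3ccc(OCOC)c(OCOC)c3)c2O1 | intermediate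
17 | (4R)-8-[(2E)-3-(3,4-dihydroxyphenyl)prop-2-enoyl]-5,7-dihydroxy-4-phenyl-3,4-dihydro-2H-chromen-2-one | O=C1C[C@H](c2ccccc2)c2c(O)cc(O)c(C(=O)/C=C/c3ccc(O)c(O)c3)c2O1 | target

Total steps: 5. Longest linear sequence: 5 steps (1 → 5 → 10 → 14 → 16 → 17).

Steps most likely to fail:

Step 2 (key step). A fast uncatalysed addition to the strongly stabilised quinone methide, reversible addition before lactonisation, and acidolysis of the benzyl ethers in the hot acidic stage could erode enantiomeric purity or material. The fallback would set the stereocentre by aryl transfer instead of by annulation. Setting out from 1, hydroarylation–lactonisation with ethyl propiolate (Pd(OAc)2, NaOAc, HCO2H, rt) at the ring carbon ortho to the free phenol would give 8-acetyl-5,7-bis(benzyloxy)-2H-chromen-2-one F1. Hayashi–Miyaura 1,4-addition of phenylboronic acid (Rh(acac)(C2H4)2, (R)-SEGPHOS [(R)-5,5′-bis(diphenylphosphino)-4,4′-bi-1,3-benzodioxole], dioxane–H2O, 60 °C; ligand enantiomer chosen to give 4R) would then come back to the route at 10.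

Step 1. Attack at the ring carbon between the two benzyloxy groups, a second arylation of the benzylic cation by another molecule of 1, and premature loss of sulfinate during isolation could all cut the supply of 5. The fallback would deliver the benzylic carbon through a boron tether that can reach only the ortho position. Setting out from 1, condensation with benzaldehyde 2 and phenylboronic acid (EtCO2H cat., toluene, reflux, water removal) would give 1-[5,7-bis(benzyloxy)-2,4-diphenyl-4H-1,3,2-benzodioxaborinin-8-yl]ethan-1-one F2. Oxidative release of boron (H2O2, THF–H2O, rt) would come back to the route at benzhydrol 4, which 3 in HCO2H–CH2Cl2 would convert into 5 as in step 1.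

Step 3. Slow condensation of the hindered ketone, conjugate addition of the freed phenol to the new enone on acidification (flavanone formation), and partial loss of the acetals at low pH are the likely failures. The fallback would make the enone by olefination, with the lactone never opened. Setting out from 10, α-bromination (CuBr2, EtOAc–CHCl3, reflux) would give (4R)-5,7-bis(benzyloxy)-8-(bromoacetyl)-4-phenyl-3,4-dihydro-2H-chromen-2-one F3. PPh3 (toluene, rt) would give {2-[(4R)-5,7-bis(benzyloxy)-2-oxo-4-phenyl-3,4-dihydro-2H-chromen-8-yl]-2-oxoethyl}triphenylphosphonium bromide F4, and brief treatment with aqueous Na2CO3 would give the stabilised ylide (4R)-5,7-bis(benzyloxy)-4-phenyl-8-[(triphenyl-λ5-phosphanylidene)acetyl]-3,4-dihydro-2H-chromen-2-one F5. Wittig reaction of F5 with aldehyde 11 (toluene, 90 °C) would come back to the route at 16, so that step 4 would not be needed.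

**Further compounds**
F1 | step 2 | 8-acetyl-5,7-bis(benzyloxy)-2H-chromen-2-one | CC(=O)c1c(OCc2ccccc2)cc(OCc2ccccc2)c2ccc(=O)oc12
F2 | step 1 | 1-[5,7-bis(benzyloxy)-2,4-diphenyl-4H-1,3,2-benzodioxaborinin-8-yl]ethan-1-one (racemic) | CC(=O)c1c(OCc2ccccc2)cc(OCc2ccccc2)c2c1OB(c1ccccc1)OC2c1ccccc1
F3 | step 3 | (4R)-5,7-bis(benzyloxy)-8-(bromoacetyl)-4-phenyl-3,4-dihydro-2H-chromen-2-one | O=C1C[C@H](c2ccccc2)c2c(OCc3ccccc3)cc(OCc3ccccc3)c(C(=O)CBr)c2O1
F4 | step 3 | {2-[(4R)-5,7-bis(benzyloxy)-2-oxo-4-phenyl-3,4-dihydro-2H-chromen-8-yl]-2-oxoethyl}triphenylphosphonium bromide | O=C1C[C@H](c2ccccc2)c2c(OCc3ccccc3)cc(OCc3ccccc3)c(C(=O)C[P+](c3ccccc3)(c3ccccc3)c3ccccc3)c2O1.[Br-]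
F5 | step 3 | (4R)-5,7-bis(benzyloxy)-4-phenyl-8-[(triphenyl-λ5-phosphanylidene)acetyl]-3,4-dihydro-2H-chromen-2-one | O=C1C[C@H](c2ccccc2)c2c(OCc3ccccc3)cc(OCc3ccccc3)c(C(=O)C=P(c3ccccc3)(c3ccccc3)c3ccccc3)c2O1
A1 | direct plan | 1-[2,4-bis(benzyloxy)-6-{[(2R,3E)-4-phenylbut-3-en-2-yl]oxy}phenyl]ethan-1-one | C[C@@H](Oc1cc(OCc2ccccc2)cc(OCc2ccccc2)c1C(C)=O)/C=C/c1ccccc1
A2 | direct plan | 1-{4,6-bis(benzyloxy)-2-hydroxy-3-[(1R,2E)-1-phenylbut-2-en-1-yl]phenyl}ethan-1-one | C/C=C/[C@H](c1ccccc1)c1c(O)c(C(C)=O)c(OCc2ccccc2)cc1OCc1ccccc1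
A3 | direct plan | 1-{4,6-bis(benzyloxy)-2-hydroxy-3-[(1R)-1-phenylprop-2-en-1-yl]phenyl}ethan-1-one | C=C[C@H](c1ccccc1)c1c(O)c(C(C)=O)c(OCc2ccccc2)cc1OCc1ccccc1
A4 | direct plan | 1-{4,6-bis(benzyloxy)-2-hydroxy-3-[(1R)-3-hydroxy-1-phenylpropyl]phenyl}ethan-1-one | OCC[C@H](c1ccccc1)c1c(O)c(C(C)=O)c(OCc2ccccc2)cc1OCc1ccccc1
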